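**Retrosynthetic overview** (ring A = catechol benzo ring, ring B = dihydro carbocycle, ring C = pyrone)
1. Ring C is made last: the 6-carboxy-2-pyrone is opened at its ring C–O and carboxyl C–O bonds to a 3,4,5-trihydroxyphenyl group (O2 cleavage between two hydroxylated carbons, then lactonisation).
2. The pentaphenol acid comes from its penta-O-benzyl ether, and that from an N-acyl oxazolidinone by hydrolysis.
3. Ring B is opened at C1–C8a: Friedel–Crafts closure of a benzylic carbinol, which sets C1 trans to C2.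
4. The carbinol is an Evans syn-aldol adduct (C1–C2 bond, C2 set by the auxiliary) of an arylidene-succinyl oxazolidinone and 3,4,5-tris(benzyloxy)benzaldehyde.
5. The acyl unit is the Stobbe half-ester of 3,4-bis(benzyloxy)benzaldehyde and dimethyl succinate, which puts CO2Me on C3 and the free CO2H on C2; ring A and the pendant aryl come with the aldehydes, so the ring order is B, then C.

Assumption: the target is read from its SMILES as the (1R,2S), 1,2-trans isomer; 3,4,5-tris(benzyloxy)benzaldehyde and (R)-4-benzyloxazolidin-2-one are taken as purchasable.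

**Route**

Step 1
Reactants: 1 3,4-bis(benzyloxy)benzaldehyde; 2 dimethyl succinate
Product: 3 (E)-4-[3,4-bis(benzyloxy)phenyl]-3-(methoxycarbonyl)but-3-enoic acid
Conditions: NaOMe (2 equiv), MeOH, reflux; then aq. HCl
Reagents that add atoms: none
Why: Stobbe condensation, in which the succinate enolate adds to the aldehyde, the alkoxide lactonises onto the remote ester and E1cB opening of that paraconic lactone gives the E-arylidene half-ester with the methyl ester on the alkene carbon (later C3) and the free acid on the CH2 arm (later C2), as the target requires; no stereocentre is formed.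

Step 2
Reactants: 3 (E)-4-[3,4-bis(benzyloxy)phenyl]-3-(methoxycarbonyl)but-3-enoic acid; 4 (R)-4-benzyloxazolidin-2-one
Product: 6 (R)-4-benzyl-3-[(E)-4-[3,4-bis(benzyloxy)phenyl]-3-(methoxycarbonyl)but-3-enoyl]oxazolidin-2-one, via mixed pivalic anhydride 5 (not isolated)
Conditions: PivCl, Et3N, THF, −20 °C; then LiCl, 4, −20 °C → rt
Reagents that add atoms: pivaloyl chloride CC(C)(C)C(=O)Cl (its atoms stay only in 5)
Why: N-acylation of an Evans oxazolidinone through the mixed pivalic anhydride (the one-pot LiCl/Et3N variant), in which the auxiliary nitrogen attacks the less hindered acyl carbon of 5 and the mild conditions leave the E-alkene, the methyl ester and the benzyl ethers untouched; no stereocentre is formed.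

Step 3
Reactants: 6 (R)-4-benzyl-3-[(E)-4-[3,4-bis(benzyloxy)phenyl]-3-(methoxycarbonyl)but-3-enoyl]oxazolidin-2-one; 7 3,4,5-tris(benzyloxy)benzaldehyde
Product: 9 (R)-4-benzyl-3-[(2R,3R)-2-[(E)-2-[3,4-bis(benzyloxy)phenyl]-1-(methoxycarbonyl)ethenyl]-3-hydroxy-3-[3,4,5-tris(benzyloxy)phenyl]propanoyl]oxazolidin-2-one, via dibutylboron Z-enolate 8 (not isolated)
Conditions: Bu2BOTf, iPr2NEt, CH2Cl2, −78 → 0 °C; then 7, −78 → 0 °C; pH 7 buffer/MeOH work-up
Reagents that add atoms: dibutylboron triflate CCCCB(CCCC)OS(=O)(=O)C(F)(F)F (its Bu2B group stays only in 8)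
Why: Evans syn-aldol reaction, in which soft enolisation gives the Z-boron enolate that reacts at its alpha carbon through a closed Zimmerman–Traxler chair with the auxiliary carbonyl dipole-opposed, so the (R)-benzyl group shields one enolate face and sets C2 as 2R (the same spatial arrangement as the 2S centre of the final ring system) together with the 3R carbinol, which is consumed in step 4.

Step 4
Reactants: 9 (R)-4-benzyl-3-[(2R,3R)-2-[(E)-2-[3,4-bis(benzyloxy)phenyl]-1-(methoxycarbonyl)ethenyl]-3-hydroxy-3-[3,4,5-tris(benzyloxy)phenyl]propanoyl]oxazolidin-2-one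
Product: 10 (R)-4-benzyl-3-[(1R,2S)-6,7-bis(benzyloxy)-3-(methoxycarbonyl)-1-[3,4,5-tris(benzyloxy)phenyl]-1,2-dihydronaphthalene-2-carbonyl]oxazolidin-2-one
Conditions: TFA, CH2Cl2, −20 → 0 °C
Reagents that add atoms: none
Why: intramolecular Friedel–Crafts alkylation, in which acid ionises the electron-rich benzylic carbinol and the bis(benzyloxy)phenyl ring, held cis to C2 on the E-alkene, closes ring B at its position para to the C6 ether, the new aryl-bearing centre forming trans to the bulky C2 acyl group (1R) on the half-chair transition state; because the auxiliary is still attached, any stereochemical leak appears as a separable diastereomer.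

Step 5
Reactants: 10 (R)-4-benzyl-3-[(1R,2S)-6,7-bis(benzyloxy)-3-(methoxycarbonyl)-1-[3,4,5-tris(benzyloxy)phenyl]-1,2-dihydronaphthalene-2-carbonyl]oxazolidin-2-one
Product: 12 (1R,2S)-6,7-bis(benzyloxy)-3-(methoxycarbonyl)-1-[3,4,5-tris(benzyloxy)phenyl]-1,2-dihydronaphthalene-2-carboxylic acid, via percarboxylic acid 11 (not isolated)
Conditions: LiOH, H2O2, THF/H2O, 0 °C; then aq. Na2SO3; aq. HCl
Reagents that add atoms: hydrogen peroxide OO
Why: Evans auxiliary hydrolysis, in which the hydroperoxide anion attacks the exocyclic imide carbonyl selectively to give the peracid that sulfite reduces to the acid, under conditions too mild to saponify the hindered conjugated methyl ester or to disturb C1, while C2 keeps its thermodynamically preferred trans arrangement.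

Step 6
Reactants: 12 (1R,2S)-6,7-bis(benzyloxy)-3-(methoxycarbonyl)-1-[3,4,5-tris(benzyloxy)phenyl]-1,2-dihydronaphthalene-2-carboxylic acid
Product: 13 (1R,2S)-6,7-dihydroxy-3-(methoxycarbonyl)-1-(3,4,5-trihydroxyphenyl)-1,2-dihydronaphthalene-2-carboxylic acid
Conditions: BCl3, pentamethylbenzene, CH2Cl2, −78 °C; then MeOH/H2O; handled under Ar
Reagents that add atoms: none
Why: Lewis-acid debenzylation with a non-basic cation scavenger removes all five benzyl ethers at low temperature without touching the trisubstituted alkene (which hydrogenolysis would reduce), the methyl ester or the stereocentres, the pentamethylbenzene trapping benzyl cations before they can alkylate the electron-rich rings.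

Step 7
Reactants: 13 (1R,2S)-6,7-dihydroxy-3-(methoxycarbonyl)-1-(3,4,5-trihydroxyphenyl)-1,2-dihydronaphthalene-2-carboxylic acid
Product: 16 (1R,2S)-1-(6-carboxy-2-oxo-2H-pyran-4-yl)-6,7-dihydroxy-3-(methoxycarbonyl)-1,2-dihydronaphthalene-2-carboxylic acid (the target), via hydroxymuconic anhydride 14 (not isolated), via oxohexenedioic acid 15 (not isolated)
Conditions: FeCl3 + tris(2-pyridylmethyl)amine (TPA) (1:1, 2.2 equiv), 2,6-lutidine, O2 (1 atm), dry DMF, 0 → 25 °C; then 2 M HCl, EtOAc, 25–40 °C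
Reagents that add atoms: dioxygen O=O; water O
Why: Proposed new method: the trihydroxyphenyl ring binds a ferric [Fe(TPA)]3+ unit as a catecholate through two adjacent oxygens, O2 attacks the ring carbon of the ferrous-semiquinone resonance form and Criegee acyl migration inserts one oxygen atom between the two oxygen-bearing carbons (new C–O bonds) to give anhydride 14, which aqueous acid opens to the 2-hydroxymuconic acid whose 2-oxo tautomer 15 is closed by the carboxyl held cis on the ring-derived alkene and dehydrated to the 6-carboxy-2-pyrone (lactone C–O bond), either adjacent oxygen pair giving the same pyrone by the local symmetry of the ring, while the acrylate-conjugated, electron-poorer catechol of ring A is expected to sit as an O2-inert ferric catecholate and the two stereocentres are not involved; the closest known reaction type is the intradiol catechol-dioxygenase model cleavage of catechols to muconic anhydrides by ferric TPA catecholates and O2, which has not been shown for a pyrogallol on a lignan core or coupled to pyrone-forming lactonisation.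

**Compound list**
1 | 3,4-bis(benzyloxy)benzaldehyde | O=Cc1ccc(OCc2ccccc2)c(OCc2ccccc2)c1 | starting material
2 | dimethyl succinate | COC(=O)CCC(=O)OC | starting material
3 | (E)-4-[3,4-bis(benzyloxy)phenyl]-3-(methoxycarbonyl)but-3-enoic acid | COC(=O)/C(=C/c1ccc(OCc2ccccc2)c(OCc2ccccc2)c1)CC(=O)O | intermediate
4 | (R)-4-benzyloxazolidin-2-one | O=C1N[C@H](Cc2ccccc2)CO1 | starting material
5 | mixed anhydride of 3 with pivalic acid | COC(=O)/C(=C/c1ccc(OCc2ccccc2)c(OCc2ccccc2)c1)CC(=O)OC(=O)C(C)(C)C | intermediate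
6 | (R)-4-benzyl-3-[(E)-4-[3,4-bis(benzyloxy)phenyl]-3-(methoxycarbonyl)but-3-enoyl]oxazolidin-2-one | COC(=O)/C(=C/c1ccc(OCc2ccccc2)c(OCc2ccccc2)c1)CC(=O)N1[C@H](Cc2ccccc2)COC1=O | intermediate
7 | 3,4,5-tris(benzyloxy)benzaldehyde | O=Cc1cc(OCc2ccccc2)c(OCc2ccccc2)c(OCc2ccccc2)c1 | starting material
8 | dibutylboron (1Z,3E)-enolate of 6: (R)-4-benzyl-3-[(1Z,3E)-4-[3,4-bis(benzyloxy)phenyl]-1-(dibutylboryloxy)-3-(methoxycarbonyl)buta-1,3-dienyl]oxazolidin-2-one | CCCCB(CCCC)O/C(=C\C(=C/c1ccc(OCc2ccccc2)c(OCc2ccccc2)c1)C(=O)OC)N1[C@H](Cc2ccccc2)COC1=O | intermediate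
9 | (R)-4-benzyl-3-[(2R,3R)-2-[(E)-2-[3,4-bis(benzyloxy)phenyl]-1-(methoxycarbonyl)ethenyl]-3-hydroxy-3-[3,4,5-tris(benzyloxy)phenyl]propanoyl]oxazolidin-2-one (syn-aldol adduct) | COC(=O)/C(=C/c1ccc(OCc2ccccc2)c(OCc2ccccc2)c1)[C@H]([C@@H](O)c1cc(OCc2ccccc2)c(OCc2ccccc2)c(OCc2ccccc2)c1)C(=O)N1[C@H](Cc2ccccc2)COC1=O | intermediate
10 | (R)-4-benzyl-3-[(1R,2S)-6,7-bis(benzyloxy)-3-(methoxycarbonyl)-1-[3,4,5-tris(benzyloxy)phenyl]-1,2-dihydronaphthalene-2-carbonyl]oxazolidin-2-one | COC(=O)C1=Cc2cc(OCc3ccccc3)c(OCc3ccccc3)cc2[C@@H](c2cc(OCc3ccccc3)c(OCc3ccccc3)c(OCc3ccccc3)c2)[C@@H]1C(=O)N1[C@H](Cc2ccccc2)COC1=O | intermediate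
11 | (1R,2S)-6,7-bis(benzyloxy)-3-(methoxycarbonyl)-1-[3,4,5-tris(benzyloxy)phenyl]-1,2-dihydronaphthalene-2-carboperoxoic acid (formed as its lithium salt) | COC(=O)C1=Cc2cc(OCc3ccccc3)c(OCc3ccccc3)cc2[C@@H](c2cc(OCc3ccccc3)c(OCc3ccccc3)c(OCc3ccccc3)c2)[C@@H]1C(=O)OO | intermediate
12 | (1R,2S)-6,7-bis(benzyloxy)-3-(methoxycarbonyl)-1-[3,4,5-tris(benzyloxy)phenyl]-1,2-dihydronaphthalene-2-carboxylic acid | COC(=O)C1=Cc2cc(OCc3ccccc3)c(OCc3ccccc3)cc2[C@@H](c2cc(OCc3ccccc3)c(OCc3ccccc3)c(OCc3ccccc3)c2)[C@@H]1C(=O)O | intermediate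
13 | (1R,2S)-6,7-dihydroxy-3-(methoxycarbonyl)-1-(3,4,5-trihydroxyphenyl)-1,2-dihydronaphthalene-2-carboxylic acid | COC(=O)C1=Cc2cc(O)c(O)cc2[C@@H](c2cc(O)c(O)c(O)c2)[C@@H]1C(=O)O | intermediate
14 | (1R,2S)-6,7-dihydroxy-1-(6-hydroxy-2,7-dioxo-2,7-dihydrooxepin-4-yl)-3-(methoxycarbonyl)-1,2-dihydronaphthalene-2-carboxylic acid (2-hydroxymuconic anhydride) | COC(=O)C1=Cc2cc(O)c(O)cc2[C@@H](C2=CC(=O)OC(=O)C(O)=C2)[C@@H]1C(=O)O | intermediate
15 | (2E)-3-[(1R,2S)-2-carboxy-6,7-dihydroxy-3-(methoxycarbonyl)-1,2-dihydronaphthalen-1-yl]-5-oxohex-2-enedioic acid (2-oxo tautomer of the ring-opened 2-hydroxymuconic acid; CH2 and CO2H cis on the alkene) | COC(=O)C1=Cc2cc(O)c(O)cc2[C@@H](/C(=C/C(=O)O)CC(=O)C(=O)O)[C@@H]1C(=O)O | intermediate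
16 | (1R,2S)-1-(6-carboxy-2-oxo-2H-pyran-4-yl)-6,7-dihydroxy-3-(methoxycarbonyl)-1,2-dihydronaphthalene-2-carboxylic acid (CNP0333269.1) | COC(=O)C1=Cc2cc(O)c(O)cc2[C@@H](c2cc(C(=O)O)oc(=O)c2)[C@@H]1C(=O)O | target

**Step count**
Total steps: 7. Longest linear sequence: 7 steps (1 → 16).

**Steps most likely to fail, with fallbacks**

Step 7 (the proposed new oxidation). The risks are over-oxidation of ring A, oxidative aromatisation of ring B through a quinone methide, and sluggish lactonisation. The fallback uses known, stoichiometric, metal-free chemistry and sets out from 13. One equivalent of o-chloranil (MeCN/Et2O, −40 °C) oxidises the more electron-rich trihydroxyphenyl ring to the hydroxy-o-quinone (1R,2S)-6,7-dihydroxy-1-(5-hydroxy-3,4-dioxocyclohexa-1,5-dien-1-yl)-3-(methoxycarbonyl)-1,2-dihydronaphthalene-2-carboxylic acid F1. mCPBA (CH2Cl2, −40 → 0 °C) then inserts oxygen between the two quinone carbonyls, the long-known Baeyer–Villiger-type ring expansion of o-quinones to muconic anhydrides. This returns to the route at 14, and the aqueous acid treatment of step 7 carries it through 15 to 16.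

Step 4 (Friedel–Crafts closure of ring B). The risks are E1 loss of the C2 proton instead of ring closure and lactonisation of the carbinol onto the methyl ester. The fallback sets out from 9 and accepts the elimination. MsCl/Et3N (CH2Cl2, 0 °C) gives the mesylate (R)-4-benzyl-3-[(2R,3R)-2-[(E)-2-[3,4-bis(benzyloxy)phenyl]-1-(methoxycarbonyl)ethenyl]-3-(methylsulfonyloxy)-3-[3,4,5-tris(benzyloxy)phenyl]propanoyl]oxazolidin-2-one F2. DBU eliminates it to the bis(arylidene) imide (R)-4-benzyl-3-[(2E,3E)-4-[3,4-bis(benzyloxy)phenyl]-3-(methoxycarbonyl)-2-[3,4,5-tris(benzyloxy)benzylidene]but-3-enoyl]oxazolidin-2-one F3. Sc(OTf)3, chelated by the acyl oxazolidinone, then activates that enoyl unit for an intramolecular conjugate Friedel–Crafts alkylation in CH2Cl2; this is the known acid-induced cyclisation of dibenzylidenesuccinates to trans-1-aryl-1,2-dihydronaphthalenes. It returns to the route at 10, formed together with its diastereomer (R)-4-benzyl-3-[(1S,2R)-6,7-bis(benzyloxy)-3-(methoxycarbonyl)-1-[3,4,5-tris(benzyloxy)phenyl]-1,2-dihydronaphthalene-2-carbonyl]oxazolidin-2-one F4, which is removed by chromatography.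

Step 5 (auxiliary hydrolysis). The risks are slow attack at the hindered exocyclic carbonyl, opening of the oxazolidinone ring, and epimerisation at C2 before cleavage. The fallback sets out from 10 and avoids peroxide. BnOLi (from BnOH and n-BuLi; THF, −20 → 0 °C) transfers the acyl group to benzyl alcohol and gives 2-benzyl 3-methyl (1R,2S)-6,7-bis(benzyloxy)-1-[3,4,5-tris(benzyloxy)phenyl]-1,2-dihydronaphthalene-2,3-dicarboxylate F5 with release of 4. F5 is then put through the conditions of step 6, where BCl3/pentamethylbenzene removes the benzyl ester together with the five benzyl ethers. This returns to the route at 13 and bypasses 12.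

**Further compounds**
F1 | step 7 | (1R,2S)-6,7-dihydroxy-1-(5-hydroxy-3,4-dioxocyclohexa-1,5-dien-1-yl)-3-(methoxycarbonyl)-1,2-dihydronaphthalene-2-carboxylic acid | COC(=O)C1=Cc2cc(O)c(O)cc2[C@@H](C2=CC(=O)C(=O)C(O)=C2)[C@@H]1C(=O)O
F2 | step 4 | (R)-4-benzyl-3-[(2R,3R)-2-[(E)-2-[3,4-bis(benzyloxy)phenyl]-1-(methoxycarbonyl)ethenyl]-3-(methylsulfonyloxy)-3-[3,4,5-tris(benzyloxy)phenyl]propanoyl]oxazolidin-2-one | COC(=O)/C(=C/c1ccc(OCc2ccccc2)c(OCc2ccccc2)c1)[C@H]([C@@H](OS(C)(=O)=O)c1cc(OCc2ccccc2)c(OCc2ccccc2)c(OCc2ccccc2)c1)C(=O)N1[C@H](Cc2ccccc2)COC1=O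
F3 | step 4 | (R)-4-benzyl-3-[(2E,3E)-4-[3,4-bis(benzyloxy)phenyl]-3-(methoxycarbonyl)-2-[3,4,5-tris(benzyloxy)benzylidene]but-3-enoyl]oxazolidin-2-one | COC(=O)/C(=C/c1ccc(OCc2ccccc2)c(OCc2ccccc2)c1)C(=C\c1cc(OCc2ccccc2)c(OCc2ccccc2)c(OCc2ccccc2)c1)/C(=O)N1[C@H](Cc2ccccc2)COC1=O
F4 | step 4 | (R)-4-benzyl-3-[(1S,2R)-6,7-bis(benzyloxy)-3-(methoxycarbonyl)-1-[3,4,5-tris(benzyloxy)phenyl]-1,2-dihydronaphthalene-2-carbonyl]oxazolidin-2-one | COC(=O)C1=Cc2cc(OCc3ccccc3)c(OCc3ccccc3)cc2[C@H](c2cc(OCc3ccccc3)c(OCc3ccccc3)c(OCc3ccccc3)c2)[C@H]1C(=O)N1[C@H](Cc2ccccc2)COC1=O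
F5 | step 5 | 2-benzyl 3-methyl (1R,2S)-6,7-bis(benzyloxy)-1-[3,4,5-tris(benzyloxy)phenyl]-1,2-dihydronaphthalene-2,3-dicarboxylate | COC(=O)C1=Cc2cc(OCc3ccccc3)c(OCc3ccccc3)cc2[C@@H](c2cc(OCc3ccccc3)c(OCc3ccccc3)c(OCc3ccccc3)c2)[C@@H]1C(=O)OCc1ccccc1
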